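**Plan**
1. Retrosynthesis: the C8–C8' biaryl bond is cut first, so the C30 target falls into two molecules of one C15 phenol, (1S,4S)-7-hydroxycalamenene 12 (calamenene numbering: C1 carries CH3, C4 isopropyl, C6 CH3, C7 OH). Then follow the C4–isopropyl bond with the C3=C4 unsaturation, the C4–C4a bond, the C1–H bond, the C1=CH2 bond and the aryl–C1 bond, back to aryl bromide 1 and succinic anhydride 2.
2. Forward: aromatic ring A is bought with 1, the four-carbon chain comes from 2, the saturated ring B closes by Friedel–Crafts acylation para to OCH3, and the second half arises in the last step by oxidative dehydrodimerisation of the free phenol 12.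
3. Enabling feature: in ring A of 12 the aryloxyl spin sits on O, C6, C8 and C4a. C6 carries CH3 and C4a is the ring-fusion carbon, so C8 is the only carbon whose coupling can be followed by rearomatisation.
4. Stereochemistry: C1 (S) comes from a carboxy-directed iridium-catalysed asymmetric hydrogenation (catalyst control). C4 (S, cis to C1) comes from hydrogenation of C3=C4 anti to the pseudoaxial C1 methyl (substrate control). The dimerisation carries both centres unchanged into each half.

Key step: step 8

Remark on the chemistry: the target SMILES fixes the four carbon stereocentres but not the sense of the hindered C8–C8' axis, so either atropisomer is taken to meet it and the axis is accepted as it forms.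

**Step 1**
Reactants: 1 4-bromo-2-methoxy-1-methylbenzene; 2 succinic anhydride
Product: 4 4-(3-methoxy-4-methylphenyl)-4-oxobutanoic acid, via arylmagnesium bromide 3 (not isolated)
Conditions: Mg, THF, reflux; then added to 2 (1.5 equiv), THF, −78 °C to 0 °C; 1 M HCl
Reagents that add atoms: none
Why: Grignard acylation of a cyclic anhydride should stop after one addition at low temperature because the keto-carboxylate formed is deactivated, and the position of Br in 1 places the chain meta to OCH3 and para to CH3.

**Step 2**
Reactants: 4 4-(3-methoxy-4-methylphenyl)-4-oxobutanoic acid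
Product: 5 4-(3-methoxy-4-methylphenyl)pent-4-enoic acid
Conditions: MePPh3Br (2.2 equiv), t-BuOK (3.3 equiv), THF, 0 °C to 25 °C; 1 M HCl
Reagents that add atoms: methyltriphenylphosphonium bromide, C[P+](c1ccccc1)(c1ccccc1)c1ccccc1.[Br-]
Why: Wittig methylenation of the aryl ketone should proceed cleanly while the extra base holds the acid as its unreactive carboxylate.

**Step 3**
Reactants: 5 4-(3-methoxy-4-methylphenyl)pent-4-enoic acid
Product: 6 (4S)-4-(3-methoxy-4-methylphenyl)pentanoic acid
Conditions: H2 (6 atm), [Ir(cod)(L)][B(3,5-(CF3)2C6H3)4] (1 mol%; L = spiro phosphine–oxazoline 7-[bis(3,5-di-tert-butylphenyl)phosphanyl]-7'-(4-benzyl-4,5-dihydro-1,3-oxazol-2-yl)-1,1'-spirobiindane, antipode that gives the S acid), NEt3 (0.5 equiv), MeOH, 25–45 °C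
Reagents that add atoms: none
Why: In this carboxy-directed iridium-catalysed asymmetric hydrogenation of a 1,1-disubstituted aryl alkene, carboxylate binding to the metal hydride should fix the alkene face shown to the chiral P,N ligand and suppress isomerisation, so the benzylic methyl centre is set S by the catalyst.

**Step 4**
Reactants: 6 (4S)-4-(3-methoxy-4-methylphenyl)pentanoic acid
Product: 7 (4S)-6-methoxy-4,7-dimethyl-3,4-dihydronaphthalen-1(2H)-one
Conditions: Eaton's reagent (7.7 wt% P4O10 in CH3SO3H), 25 °C
Reagents that add atoms: none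
Why: Intramolecular Friedel–Crafts acylation should close ring B at the unhindered position para to OCH3 and not at the position between chain and OCH3, and the benzylic stereocentre lies away from the reacting atoms and should not epimerise.

**Step 5**
Reactants: 7 (4S)-6-methoxy-4,7-dimethyl-3,4-dihydronaphthalen-1(2H)-one
Product: 9 (1S)-7-methoxy-1,6-dimethyl-4-(propan-2-yl)-1,2-dihydronaphthalene, via tertiary alcohol 8 (not isolated)
Conditions: i-PrMgCl, anhydrous CeCl3, THF, −78 °C to 0 °C; 1 M HCl, 0 °C; then p-TsOH·H2O (5 mol%), toluene, 60 °C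
Reagents that add atoms: isopropylmagnesium chloride, CC(C)[Mg]Cl
Why: Organocerium (Imamoto) 1,2-addition should suppress enolisation of the electron-rich aryl ketone, and E1 dehydration of the tertiary benzylic alcohol should give the conjugated endocyclic alkene, the carbinol centre being a mixture that is destroyed in the dehydration.

**Step 6**
Reactants: 9 (1S)-7-methoxy-1,6-dimethyl-4-(propan-2-yl)-1,2-dihydronaphthalene
Product: 10 (1S,4S)-7-methoxy-1,6-dimethyl-4-(propan-2-yl)-1,2,3,4-tetrahydronaphthalene
Conditions: H2 (1 atm), 10% Pd/C, EtOAc, 20 °C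
Reagents that add atoms: none
Why: In this heterogeneous catalytic hydrogenation of a trisubstituted styrene the C1 methyl sits pseudoaxial to avoid the peri C8–H and shields one face of the half-chair, so hydrogen should add to C3=C4 from the opposite face and leave the isopropyl group cis to the methyl (4S).

**Step 7**
Reactants: 10 (1S,4S)-7-methoxy-1,6-dimethyl-4-(propan-2-yl)-1,2,3,4-tetrahydronaphthalene
Product: 12 (5S,8S)-3,8-dimethyl-5-(propan-2-yl)-5,6,7,8-tetrahydronaphthalen-2-ol, via aryl dibromoborinate 11 (not isolated)
Conditions: BBr3 (1.3 equiv), CH2Cl2, −78 °C to 0 °C; H2O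
Reagents that add atoms: none
Why: In this Lewis-acid ether cleavage BBr3 binds the ether oxygen, bromide removes the methyl group by SN2 and water hydrolyses the B–O bond, with no stereocentre involved.

**Step 8**
Reactants: 12 (5S,8S)-3,8-dimethyl-5-(propan-2-yl)-5,6,7,8-tetrahydronaphthalen-2-ol (two molecules)
Product: 15 (5S,5'S,8S,8'S)-3,3',8,8'-tetramethyl-5,5'-di(propan-2-yl)-5,5',6,6',7,7',8,8'-octahydro-[1,1'-binaphthalene]-2,2'-diol, via aryloxyl radical 13 (not isolated), via bis-cyclohexadienone 14 (not isolated)
Conditions: (t-BuO)2 (0.55 equiv), PhCl, 130 °C, Ar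
Reagents that add atoms: none
Why: Thermolysis of di-tert-butyl peroxide gives tert-butoxyl radicals that abstract the phenolic hydrogen of 12 much faster than any benzylic C–H, and two aryloxyl radicals 13 (spin on O, C6, C8, C4a) pair C8 to C8' to give bis(cyclohexadienone) 14, which tautomerises twice to biphenol 15. The closest known reaction type is the peroxide- or metal-mediated oxidative dehydrodimerisation of ortho-methyl, para-substituted phenols and of 3-substituted 5,6,7,8-tetrahydro-2-naphthols to tetra-ortho-substituted 2,2'-biphenols. No ring is closed. The sp3 centres at C8 and C8' of 14 disappear on enolisation and the four existing centres are not touched; the only new stereo-element is the C8–C8' axis, whose sense the target leaves open and which only the peri C1 methyl groups of the two homochiral halves can bias, so both atropisomers may form. The selectivity needed is C8–C8' coupling over coupling through O, C6 or C4a: pairing at C6 (CH3) or C4a (ring fusion) gives dienones with no hydrogen to lose that should fall back to 13 at 130 °C, the C8–O quinol ether is the weaker and more reversible adduct, and only 14 is drained irreversibly by tautomerisation. Over-oxidation of 15 should be limited by the substoichiometric peroxide and by recovery of unreacted 12.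

**Compound list**
1 | 4-bromo-2-methoxy-1-methylbenzene | COc1cc(Br)ccc1C | starting material
2 | succinic anhydride | O=C1CCC(=O)O1 | starting material
3 | (3-methoxy-4-methylphenyl)magnesium bromide | COc1cc([Mg]Br)ccc1C | intermediate
4 | 4-(3-methoxy-4-methylphenyl)-4-oxobutanoic acid | COc1cc(C(=O)CCC(=O)O)ccc1C | intermediate
5 | 4-(3-methoxy-4-methylphenyl)pent-4-enoic acid | COc1cc(C(=C)CCC(=O)O)ccc1C | intermediate
6 | (4S)-4-(3-methoxy-4-methylphenyl)pentanoic acid | C[C@@H](CCC(=O)O)c1ccc(C)c(OC)c1 | intermediate
7 | (4S)-6-methoxy-4,7-dimethyl-3,4-dihydronaphthalen-1(2H)-one | C[C@H]1CCC(=O)c2cc(C)c(OC)cc12 | intermediate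
8 | (4S)-6-methoxy-4,7-dimethyl-1-(propan-2-yl)-1,2,3,4-tetrahydronaphthalen-1-ol (both C1 epimers) | C[C@H]1CCC(O)(C(C)C)c2cc(C)c(OC)cc12 | intermediate
9 | (1S)-7-methoxy-1,6-dimethyl-4-(propan-2-yl)-1,2-dihydronaphthalene | C[C@H]1CC=C(C(C)C)c2cc(C)c(OC)cc12 | intermediate
10 | (1S,4S)-7-methoxy-1,6-dimethyl-4-(propan-2-yl)-1,2,3,4-tetrahydronaphthalene (cis) | Cc1cc2c(cc1OC)[C@@H](C)CC[C@H]2C(C)C | intermediate
11 | dibromo{[(5S,8S)-3,8-dimethyl-5-(propan-2-yl)-5,6,7,8-tetrahydronaphthalen-2-yl]oxy}borane | Cc1cc2c(cc1OB(Br)Br)[C@@H](C)CC[C@H]2C(C)C | intermediate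
12 | (5S,8S)-3,8-dimethyl-5-(propan-2-yl)-5,6,7,8-tetrahydronaphthalen-2-ol, (1S,4S)-7-hydroxycalamenene | Cc1cc2c(cc1O)[C@@H](C)CC[C@H]2C(C)C | intermediate
13 | aryloxyl radical of 12 | Cc1cc2c(cc1[O])[C@@H](C)CC[C@H]2C(C)C | intermediate
14 | C8–C8' linked bis(cyclohexa-2,4-dienone), keto tautomer of 15 (C8 and C8' undefined) | CC1=CC2=C(C(C3C(=O)C(C)=CC4=C3[C@@H](C)CC[C@H]4C(C)C)C1=O)[C@@H](C)CC[C@H]2C(C)C | intermediate
15 | (5S,5'S,8S,8'S)-3,3',8,8'-tetramethyl-5,5'-di(propan-2-yl)-5,5',6,6',7,7',8,8'-octahydro-[1,1'-binaphthalene]-2,2'-diol | Cc1cc2c(c(-c3c(O)c(C)cc4c3[C@@H](C)CC[C@H]4C(C)C)c1O)[C@@H](C)CC[C@H]2C(C)C | target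

**Count and risks**
Total step count: 8. Longest linear sequence: 8 steps (1 to 15).

Step 8. The aryloxyl radical may pair through oxygen, may disproportionate through the C6 methyl group to an ortho-quinone methide, or the product may be oxidised further, so conversion to the C8–C8' dimer may stay low. The fallback sets out from 12 and comes back at 15. Iodination at the only free position ortho to OH (I2, morpholine, CH2Cl2, 0 °C) should give (5S,8S)-1-iodo-3,8-dimethyl-5-(propan-2-yl)-5,6,7,8-tetrahydronaphthalen-2-ol F1. O-Methylation (MeI, K2CO3, acetone, reflux) should give (1S,4S)-8-iodo-7-methoxy-1,6-dimethyl-4-(propan-2-yl)-1,2,3,4-tetrahydronaphthalene F2. Classical Ullmann homocoupling (activated Cu powder, DMF, 150 °C), which is known for aryl iodides flanked by OCH3 and an alkyl group, should give (5S,5'S,8S,8'S)-2,2'-dimethoxy-3,3',8,8'-tetramethyl-5,5'-di(propan-2-yl)-5,5',6,6',7,7',8,8'-octahydro-1,1'-binaphthalene F3. BBr3 in CH2Cl2 then cleaves both ethers to 15.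

Step 6. Facial selectivity may be poor, and palladium may move the double bond around ring B before reduction, which would scramble C1. The fallback sets out from 9 and comes back at 10. It replaces substrate control by catalyst control: homogeneous hydrogenation with a cationic iridium P,N complex, [Ir(cod)(L)][B(3,5-(CF3)2C6H3)4] (L = chiral phosphinite–oxazoline), H2 (50 bar), CH2Cl2, 25 °C. The antipode of L that matches the substrate bias is found by running both. Such catalysts reduce trisubstituted aryl alkenes without migration, and the ligand then sets C4 in concert with the C1 methyl. This fallback makes no new compound (F0).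

Step 5. The basic isopropyl nucleophile may enolise or reduce the electron-rich tetralone in place of adding to it. The fallback sets out from 6 and comes back at 9, with the isopropyl group installed before ring closure. Acid 6 is converted (1,1'-carbonyldiimidazole, then MeNH(OMe)·HCl, CH2Cl2) into (4S)-N-methoxy-4-(3-methoxy-4-methylphenyl)-N-methylpentanamide F4. i-PrMgCl (THF, 0 °C) should give (6S)-6-(3-methoxy-4-methylphenyl)-2-methylheptan-3-one F5. Acid-catalysed cyclodehydration (CF3SO3H cat., CH2Cl2, 0 °C to 25 °C), an intramolecular Friedel–Crafts attack para to OCH3 on the protonated ketone followed by loss of water, should give 9.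

**Further compounds**
F1 | step 8 | (5S,8S)-1-iodo-3,8-dimethyl-5-(propan-2-yl)-5,6,7,8-tetrahydronaphthalen-2-ol | Cc1cc2c(c(I)c1O)[C@@H](C)CC[C@H]2C(C)C
F2 | step 8 | (1S,4S)-8-iodo-7-methoxy-1,6-dimethyl-4-(propan-2-yl)-1,2,3,4-tetrahydronaphthalene | Cc1cc2c(c(I)c1OC)[C@@H](C)CC[C@H]2C(C)C
F3 | step 8 | (5S,5'S,8S,8'S)-2,2'-dimethoxy-3,3',8,8'-tetramethyl-5,5'-di(propan-2-yl)-5,5',6,6',7,7',8,8'-octahydro-1,1'-binaphthalene | Cc1cc2c(c(-c3c(OC)c(C)cc4c3[C@@H](C)CC[C@H]4C(C)C)c1OC)[C@@H](C)CC[C@H]2C(C)C
F0 | step 6 | none | none
F4 | step 5 | (4S)-N-methoxy-4-(3-methoxy-4-methylphenyl)-N-methylpentanamide | C[C@@H](CCC(=O)N(C)OC)c1ccc(C)c(OC)c1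
F5 | step 5 | (6S)-6-(3-methoxy-4-methylphenyl)-2-methylheptan-3-one | C[C@@H](CCC(=O)C(C)C)c1ccc(C)c(OC)c1
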